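**Strategy.** The ten-membered carbocycle is disconnected at C2–C3, the bond between the ring CH2 and the epoxide CH. This bond is the σ-bond of a [3,3] shift, because the C5 oxygen and a C1=C10 alkene (later the C1 ester/C10 acetate pair) flank it as in a cyclodec-1(10)-en-5-one. One anionic oxy-Cope step therefore closes the ring, cleaves the old ring bond of (S)-carvone, sets the C1=C10 geometry and leaves a C4=C5 enolate that leads to the epoxide. The precursor is a carvone-derived cyclohexanol carrying a C5 isopropenyl group, a C10 vinyl and methyl group, and the C6, C7 and C9 stereocentres.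

Key step: step 7

Remark on numbering: target ring locants are C1 = CH–OAng next to C10, C2 = CH2, C3 = epoxide CH, C4 = epoxide C(CH3), C5 = CH–OAng, C6 = CH–O-(2-methylbutanoyl), C7 = CH–isopropenyl, C8 = CH2, C9 = CH–OH, C10 = C(CH3)(OAc). All intermediates keep these locants (the six-membered ring is C5–C10). β is the face of the C7 isopropenyl group in the flat ring drawing and α the other face; Ang = (Z)-2-methylbut-2-enoyl, Ar = 4-methoxyphenyl, TBS = tert-butyldimethylsilyl.

Assumption: the 2-methylbutanoate is the (R)-ester, as the structure specifies; (R)-2-methylbutanoic acid is bought as such.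

Step 1
Reactants: 1 (S)-(+)-carvone
Product: 3 (5R,6R)-6-hydroxycarvone (6α-OH), via potassium dienolate 2 (not isolated)
Conditions: KN(SiMe3)2, THF, −78 °C; 2-(phenylsulfonyl)-3-phenyloxaziridine, −78 °C; NH4Cl aq.
Reagents that add atoms: 2-(phenylsulfonyl)-3-phenyloxaziridine, O=S(=O)(c1ccccc1)N1OC1c1ccccc1
Why: Kinetic α′-deprotonation at C6 and enolate hydroxylation by the N-sulfonyloxaziridine, with the oxidant approaching anti to the neighbouring C7 isopropenyl group, should give mainly the trans (6α) ketol.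

Step 2
Reactants: 3 (5R,6R)-6-hydroxycarvone
Product: 4 (5R,6S)-6-(4-methoxyphenoxy)carvone (6β-OAr)
Conditions: 4-MeOC6H4OH, PPh3, DIAD, toluene, 0 °C → rt
Reagents that add atoms: 4-methoxyphenol, COc1ccc(O)cc1
Why: Mitsunobu etherification of the α-ketol (SN2 next to the carbonyl) inverts C6, so the oxygen ends cis to the isopropenyl group and is at once masked as an aryl ether that tolerates organometallic reagents and strong base and is removable by oxidation.

Step 3
Reactants: 4 (5R,6S)-6-(4-methoxyphenoxy)carvone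
Product: 5 5β-hydroxy-5α-vinyl adduct of 4 [(1R,5R,6S)-6-(4-methoxyphenoxy)-2-methyl-5-(prop-1-en-2-yl)-1-vinylcyclohex-2-en-1-ol]
Conditions: CH2=CHMgBr, CeCl3, THF, −78 °C; NH4Cl aq.
Reagents that add atoms: vinylmagnesium bromide, C=C[Mg]Br
Why: CeCl3-mediated 1,2-addition to the enone, with attack anti to the C6 aryloxy and C7 isopropenyl groups, should place the vinyl group on the α face and the tertiary hydroxyl on the β face while suppressing enolisation at C6.

Step 4
Reactants: 5 5β-hydroxy-5α-vinyl adduct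
Product: 6 9β,10β-epoxide of 5
Conditions: VO(acac)2 (cat.), t-BuOOH, CH2Cl2, 0 °C → rt
Reagents that add atoms: tert-butyl hydroperoxide, CC(C)(C)OO
Why: Hydroxyl-directed epoxidation of the cyclohexenol delivers oxygen to the trisubstituted ring alkene C9=C10 on the face of the tertiary hydroxyl (β), leaving the isopropenyl group untouched and reacting faster than the monosubstituted vinyl group.

Step 5
Reactants: 6 9β,10β-epoxide of 5
Product: 7 6β-aryloxy-9β-(TBS-oxy)-10β-methyl-10α-vinyl-7β-isopropenylcyclohexan-5-one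
Conditions: t-BuMe2SiOTf, 2,6-di-tert-butyl-4-methylpyridine, CH2Cl2, −78 → −40 °C
Reagents that add atoms: tert-butyldimethylsilyl triflate, CC(C)(C)[Si](C)(C)OS(=O)(=O)C(F)(F)F
Why: Semipinacol rearrangement of the 2,3-epoxy alcohol: silyl activation of the epoxide oxygen triggers an anti-periplanar 1,2-shift of the α-vinyl group from C5 to C10 with inversion at C10, giving the C5 ketone, the quaternary C10 (α-vinyl, β-methyl) and the C9 β-oxygen, which keeps the silyl group.

Step 6
Reactants: 7 C5 ketone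
Product: 8 5β-hydroxy-5α-isopropenyl adduct of 7 (5α-isopropenyl cis to 10α-vinyl)
Conditions: CH2=C(CH3)MgBr, CeCl3, THF, −78 → 0 °C; NH4Cl aq.
Reagents that add atoms: isopropenylmagnesium bromide, CC(=C)[Mg]Br
Why: Organocerium 1,2-addition to the hindered ketone should occur from the α face, anti to the axial C6 aryloxy and C10 methyl groups, giving the tertiary alcohol whose isopropenyl group is gauche (axial/equatorial) to the C10 vinyl group as the [3,3] shift requires.

Step 7
Reactants: 8 5β-hydroxy-5α-isopropenyl-10α-vinyl cyclohexanol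
Product: 10 4-(phenylselanyl)-(1(10)Z)-cyclodec-1(10)-en-5-one (6β-OAr; 7β-isopropenyl; 9β-OTBS; C4 epimers), via potassium enolate 9 (not isolated)
Conditions: KN(SiMe3)2, 18-crown-6, THF, 0 °C → rt; PhSeCl, −78 °C
Reagents that add atoms: phenylselenyl chloride, Cl[Se]c1ccccc1
Why: Deprotonation gives the potassium alkoxide, whose charge-accelerated [3,3]-sigmatropic shift forms the C2–C3 bond between the termini of the C10 vinyl and C5 isopropenyl groups while the C5–C10 bond (the former C1–C2 bond of carvone) breaks, giving the ten-membered enolate 9 irreversibly. The closest known reaction type is the anionic oxy-Cope ring expansion of 1,2-dialkenylcyclohexanols to cyclodec-5-enones. The ten-membered ring is closed by this one bond in a six-centre chair transition state, i.e. a [3,3]-sigmatropic four-carbon expansion of the six-membered ring. No sp3 centre is created in the shift (C6, C7 and C9 are carried over; the C4 selenide centre is transient and uncontrolled), and the geometry of the new C1=C10 alkene is set by the chair: with C7 isopropenyl and C9 silyloxy equatorial, the C5 isopropenyl is axial and the C10 vinyl equatorial, so C9 sits axial in the six-centre array and the alkene should be Z, as the later anti addition across C1/C10 requires. The step needs the chair pathway from this conformer and a regiodefined enolate; the cis relation of the two alkenyl groups set in steps 5 and 6 secures the first, and the rearrangement itself places the enolate at C4=C5, where PhSeCl reacts at C4.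

Step 8
Reactants: 10 α-phenylselanyl ketone
Product: 12 (1(10)Z,3Z)-cyclodeca-1(10),3-dien-5-one (6β-OAr; 9β-OTBS), via selenoxide 11 (not isolated)
Conditions: mCPBA, CH2Cl2, −78 °C; then i-Pr2NH, −78 °C → rt
Reagents that add atoms: none
Why: Selenide oxidation and selenoxide syn elimination towards C3–H should give the endocyclic enone, and in a ring that already holds the Z C1=C10 alkene the less strained Z geometry at C3=C4 is expected.

Step 9
Reactants: 12 dienone aryl ether
Product: 13 6β-hydroxy dienone (9β-OTBS)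
Conditions: (NH4)2Ce(NO3)6, pyridine, MeCN/H2O 4:1, 0 °C
Reagents that add atoms: none
Why: Oxidative cleavage of the 4-methoxyphenyl ether (arene radical cation, loss of benzoquinone) frees the C6 hydroxyl while the silyl ether, the alkenes and the enone should survive the short cold exposure.

Step 10
Reactants: 13 6β-hydroxy dienone; 14 (R)-2-methylbutanoic acid
Product: 15 6β-[(R)-2-methylbutanoyloxy] dienone (9β-OTBS)
Conditions: DCC, DMAP (cat.), CH2Cl2, 0 °C → rt
Reagents that add atoms: none
Why: Carbodiimide (Steglich) esterification of the only free hydroxyl installs the C6 ester, with low temperature and catalytic DMAP limiting epimerisation of the α-stereocentre of the acid.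

Step 11
Reactants: 15 C6 ester silyl ether
Product: 16 9β-hydroxy dienone C6 ester
Conditions: HF·pyridine, pyridine, THF, 0 °C → rt
Reagents that add atoms: none
Why: Fluoride cleavage of the allylic silyl ether frees the C9 hydroxyl that directs the next two steps, under non-basic conditions that spare the ester and the skipped dienone.

Step 12
Reactants: 16 9β-hydroxy dienone
Product: 17 1α,10α-epoxide of 16 (epoxide trans to the C9 hydroxyl)
Conditions: mCPBA, NaHCO3, CH2Cl2, 0 °C
Reagents that add atoms: meta-chloroperbenzoic acid, OOC(=O)c1cccc(Cl)c1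
Why: Hydroxyl-directed peracid epoxidation of the Z allylic alcohol (C9–OH, C10=C1) should give the threo epoxy alcohol, as A(1,3) strain dictates for Z allylic alcohols and as peracids do with medium-ring Z-cycloalkenols, while the enone is inert and the isopropenyl group reacts more slowly.

Step 13
Reactants: 17 1α,10α-epoxy-9β-alcohol; 18 angelic acid
Product: 19 1β-angeloyloxy-9β,10α-dihydroxy-(3Z)-en-5-one
Conditions: Ti(Oi-Pr)4, CH2Cl2, rt; tartaric acid aq.
Reagents that add atoms: none
Why: Ti(Oi-Pr)4-mediated opening of the 2,3-epoxy alcohol delivers the carboxylate to the distal epoxide carbon C1 with inversion, giving the 1β-angelate and leaving the tertiary 10α-hydroxyl, i.e. net anti addition across the former Z alkene.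

Step 14
Reactants: 19 9β,10α-diol
Product: 20 9,10-O-(1-methoxyethylidene) cyclic orthoacetate of 19 (orthoester carbon as both epimers)
Conditions: MeC(OMe)3, PPTS (cat.), CH2Cl2, rt
Reagents that add atoms: trimethyl orthoacetate, CC(OC)(OC)OC
Why: Transorthoesterification ties the C9/C10 diol into a five-membered orthoacetate, a temporary ring that protects both hydroxyls and already carries the two carbons of the future C10 acetate.

Step 15
Reactants: 20 orthoacetate enone
Product: 21 5β-alcohol of 20
Conditions: Zn(BH4)2, Et2O, −20 °C; NH4Cl aq.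
Reagents that add atoms: none
Why: 1,2-Reduction of the enone by a chelating borohydride, with hydride delivered from the ring periphery to the carbonyl held syn to the C6 acyloxy oxygen (Cram-chelate model), should give the 5β alcohol cis to the C6 ester.

Step 16
Reactants: 21 5β-allylic alcohol
Product: 22 3α,4α-epoxide of 21
Conditions: mCPBA, NaHCO3, CH2Cl2, 0 °C
Reagents that add atoms: meta-chloroperbenzoic acid, OOC(=O)c1cccc(Cl)c1
Why: Hydroxyl-directed epoxidation of the second Z allylic alcohol (C5–OH, C4=C3) follows the same threo preference and should give the epoxide trans to the C5 hydroxyl, the buffer sparing the orthoester.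

Step 17
Reactants: 22 3α,4α-epoxy-5β-alcohol; 18 angelic acid
Product: 23 5β-angelate of 22
Conditions: 18, 2,4,6-Cl3C6H2COCl, Et3N, toluene, rt; then 22, toluene, 75 °C
Reagents that add atoms: none
Why: Yamaguchi-type acylation through the preformed mixed anhydride esterifies the hindered C5 hydroxyl without DMAP, conditions under which the Z geometry of the angelate is retained.

Step 18
Reactants: 23 bis-angelate orthoacetate
Product: 24 CNP0197637.1 (1β,5β-bis-angelate; 3α,4α-epoxide; 6β-(R)-2-methylbutanoate; 9β-OH; 10α-OAc)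
Conditions: AcOH/H2O 4:1, THF, 0 °C → rt
Reagents that add atoms: water, O
Why: Mild acid hydrolysis of the cyclic orthoacetate runs through the dioxolan-2-ylium ion and its hemi-orthoester, whose collapse should expel the less hindered secondary C9 oxygen and leave the acetate on the tertiary C10 oxygen (the pattern that places the acyl group on the more hindered oxygen in cyclic orthoester openings), while the epoxide and the other esters are untouched.

**Compound list**

1 | (S)-(+)-carvone | O=C1C[C@@H](C(C)=C)CC=C1C | starting material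
2 | potassium dienolate of 1 (C5–O−, C5=C6) | [K+].[O-]C1=C[C@@H](C(C)=C)CC=C1C | intermediate
3 | (5R,6R)-6-hydroxycarvone (6α-OH, trans to isopropenyl) | O=C1[C@H](O)[C@@H](C(C)=C)CC=C1C | intermediate
4 | (5R,6S)-6-(4-methoxyphenoxy)carvone (6β-OAr, cis to isopropenyl) | O=C1[C@@H](Oc2ccc(OC)cc2)[C@@H](C(C)=C)CC=C1C | intermediate
5 | (1R,5R,6S)-6-(4-methoxyphenoxy)-2-methyl-5-(prop-1-en-2-yl)-1-vinylcyclohex-2-en-1-ol (5β-OH, 5α-vinyl) | O[C@@]1(C=C)[C@@H](Oc2ccc(OC)cc2)[C@@H](C(C)=C)CC=C1C | intermediate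
6 | 9β,10β-epoxide of 5 (epoxide cis to the tertiary OH) | O[C@@]1(C=C)[C@@H](Oc2ccc(OC)cc2)[C@@H](C(C)=C)C[C@@H]3[C@@]1(C)O3 | intermediate
7 | 6β-(4-methoxyphenoxy)-9β-(TBS-oxy)-10β-methyl-10α-vinyl-7β-isopropenylcyclohexan-5-one | O=C1[C@@H](Oc2ccc(OC)cc2)[C@@H](C(C)=C)C[C@@H](O[Si](C)(C)C(C)(C)C)[C@]1(C)C=C | intermediate
8 | 5β-hydroxy-5α-isopropenyl adduct of 7 (isopropenyl cis to the C10 vinyl) | O[C@@]1(C(C)=C)[C@@H](Oc2ccc(OC)cc2)[C@@H](C(C)=C)C[C@@H](O[Si](C)(C)C(C)(C)C)[C@]1(C)C=C | intermediate
9 | potassium enolate of the ring-expanded ketone (Z C1=C10; C4=C5–O− with C3 and C6 trans) | C=C(C)[C@H]1C[C@@H](O[Si](C)(C)C(C)(C)C)/C(C)=C\CC/C(C)=C(\[O-])[C@H]1Oc2ccc(OC)cc2.[K+] | intermediate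
10 | 4-(phenylselanyl)-(1(10)Z)-cyclodec-1(10)-en-5-one, 6β-OAr, 7β-isopropenyl, 9β-OTBS (C4 epimers) | C=C(C)[C@H]1C[C@@H](O[Si](C)(C)C(C)(C)C)/C(C)=C\CCC(C)([Se]c2ccccc2)C(=O)[C@H]1Oc3ccc(OC)cc3 | intermediate
11 | selenoxide of 10 (C4 and Se epimers) | C=C(C)[C@H]1C[C@@H](O[Si](C)(C)C(C)(C)C)/C(C)=C\CCC(C)([Se](=O)c2ccccc2)C(=O)[C@H]1Oc3ccc(OC)cc3 | intermediate
12 | (1(10)Z,3Z)-cyclodeca-1(10),3-dien-5-one, 6β-OAr, 9β-OTBS | C=C(C)[C@H]1C[C@@H](O[Si](C)(C)C(C)(C)C)/C(C)=C\C/C=C(C)\C(=O)[C@H]1Oc2ccc(OC)cc2 | intermediate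
13 | 6β-hydroxy dienone, 9β-OTBS | C=C(C)[C@H]1C[C@@H](O[Si](C)(C)C(C)(C)C)/C(C)=C\C/C=C(C)\C(=O)[C@H]1O | intermediate
14 | (R)-2-methylbutanoic acid | CC[C@@H](C)C(=O)O | starting material
15 | 6β-[(R)-2-methylbutanoyloxy] dienone, 9β-OTBS | C=C(C)[C@H]1C[C@@H](O[Si](C)(C)C(C)(C)C)/C(C)=C\C/C=C(C)\C(=O)[C@H]1OC(=O)[C@H](C)CC | intermediate
16 | 9β-hydroxy dienone C6 ester | C=C(C)[C@H]1C[C@@H](O)/C(C)=C\C/C=C(C)\C(=O)[C@H]1OC(=O)[C@H](C)CC | intermediate
17 | 1α,10α-epoxide of 16 | C=C(C)[C@H]1C[C@@H](O)[C@]2(C)O[C@@H]2C/C=C(C)\C(=O)[C@H]1OC(=O)[C@H](C)CC | intermediate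
18 | angelic acid, (Z)-2-methylbut-2-enoic acid | C/C=C(/C)C(=O)O | starting material
19 | 1β-angeloyloxy-9β,10α-dihydroxy-(3Z)-en-5-one C6 ester | C=C(C)[C@H]1C[C@@H](O)[C@](C)(O)[C@@H](OC(=O)/C(C)=C\C)C/C=C(C)\C(=O)[C@H]1OC(=O)[C@H](C)CC | intermediate
20 | 9,10-O-(1-methoxyethylidene) orthoacetate of 19 (orthoester carbon: both epimers) | C=C(C)[C@H]1C[C@H]2OC(C)(OC)O[C@]2(C)[C@@H](OC(=O)/C(C)=C\C)C/C=C(C)\C(=O)[C@H]1OC(=O)[C@H](C)CC | intermediate
21 | 5β-alcohol of 20 | C=C(C)[C@H]1C[C@H]2OC(C)(OC)O[C@]2(C)[C@@H](OC(=O)/C(C)=C\C)C/C=C(C)\[C@@H](O)[C@H]1OC(=O)[C@H](C)CC | intermediate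
22 | 3α,4α-epoxide of 21 | C=C(C)[C@H]1C[C@H]2OC(C)(OC)O[C@]2(C)[C@@H](OC(=O)/C(C)=C\C)C[C@@H]3O[C@]3(C)[C@@H](O)[C@H]1OC(=O)[C@H](C)CC | intermediate
23 | 5β-angelate of 22 | C=C(C)[C@H]1C[C@H]2OC(C)(OC)O[C@]2(C)[C@@H](OC(=O)/C(C)=C\C)C[C@@H]3O[C@]3(C)[C@@H](OC(=O)/C(C)=C\C)[C@H]1OC(=O)[C@H](C)CC | intermediate
24 | CNP0197637.1, (1S,3S,4S,5S,6S,7R,9R,10S) in the numbering used here, (R)-2-methylbutanoate | C=C(C)[C@H]1C[C@@H](O)[C@](C)(OC(C)=O)[C@@H](OC(=O)/C(C)=C\C)C[C@@H]2O[C@]2(C)[C@@H](OC(=O)/C(C)=C\C)[C@H]1OC(=O)[C@H](C)CC | target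

**Total steps:** 18. **Longest linear sequence:** 18 steps (1 → 24).

**Steps most likely to fail**

Step 7. The rearrangement may leave the chair pathway (boat, or the ring-flipped conformer) and give the E alkene, or the hindered alkoxide may fragment under the basic conditions. Fallback with a neutral shift: from 8, silylation (Me3SiOTf, Et3N) gives the trimethylsilyl ether F1. Thermal siloxy-Cope rearrangement (toluene, 190 °C, sealed, base-washed glass) gives the trimethylsilyl enol ether F2. Selenenylation of the silyl enol ether with PhSeCl (CH2Cl2, −78 °C) returns to the route at 10.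

Step 8. The syn elimination may lose geometric or regiochemical control, giving the E enone or the exocyclic methylene isomer. Fallback by equilibration: from 10, the elimination product is taken on even if it is the (1(10)Z,3E)-dienone F3. Catalytic I2 under visible light in CH2Cl2 (reversible iodine-atom addition) should isomerise it to the less strained Z,Z isomer, returning to the route at 12.

Step 18. The hemi-orthoester may collapse in the other direction, or the acetyl group may migrate from the tertiary to the secondary oxygen once formed. Fallback with stepwise acylation: from 19, selective silylation of the secondary C9 hydroxyl (t-BuMe2SiOTf, 2,6-lutidine, −78 °C) gives the 9-O-silyl ether F4. Forced acetylation of the tertiary hydroxyl (Ac2O, Sc(OTf)3 cat., MeCN, −20 °C) gives the C10 acetate F5. Zn(BH4)2 reduction gives the 5β-alcohol F6, buffered mCPBA gives the 3α,4α-epoxide F7, and Yamaguchi angeloylation gives the 9-O-silyl ether of the target F8. HF·pyridine then returns to the route at 24.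

Further compounds
F1 | step 7 | trimethylsilyl ether of 8 | C[Si](C)(C)O[C@@]1(C(C)=C)[C@@H](Oc2ccc(OC)cc2)[C@@H](C(C)=C)C[C@@H](O[Si](C)(C)C(C)(C)C)[C@]1(C)C=C
F2 | step 7 | trimethylsilyl enol ether (C4=C5–OSiMe3) of the ring-expanded ketone | C=C(C)[C@H]1C[C@@H](O[Si](C)(C)C(C)(C)C)/C(C)=C\CC/C(C)=C(\O[Si](C)(C)C)[C@H]1Oc2ccc(OC)cc2
F3 | step 8 | (1(10)Z,3E)-isomer of dienone 12 | C=C(C)[C@H]1C[C@@H](O[Si](C)(C)C(C)(C)C)/C(C)=C\C/C=C(C)/C(=O)[C@H]1Oc2ccc(OC)cc2
F4 | step 18 | 9-O-tert-butyldimethylsilyl ether of 19 | C=C(C)[C@H]1C[C@@H](O[Si](C)(C)C(C)(C)C)[C@](C)(O)[C@@H](OC(=O)/C(C)=C\C)C/C=C(C)\C(=O)[C@H]1OC(=O)[C@H](C)CC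
F5 | step 18 | C10 acetate of F4 | C=C(C)[C@H]1C[C@@H](O[Si](C)(C)C(C)(C)C)[C@](C)(OC(C)=O)[C@@H](OC(=O)/C(C)=C\C)C/C=C(C)\C(=O)[C@H]1OC(=O)[C@H](C)CC
F6 | step 18 | 5β-alcohol from F5 | C=C(C)[C@H]1C[C@@H](O[Si](C)(C)C(C)(C)C)[C@](C)(OC(C)=O)[C@@H](OC(=O)/C(C)=C\C)C/C=C(C)\[C@@H](O)[C@H]1OC(=O)[C@H](C)CC
F7 | step 18 | 3α,4α-epoxide of F6 | C=C(C)[C@H]1C[C@@H](O[Si](C)(C)C(C)(C)C)[C@](C)(OC(C)=O)[C@@H](OC(=O)/C(C)=C\C)C[C@@H]2O[C@]2(C)[C@@H](O)[C@H]1OC(=O)[C@H](C)CC
F8 | step 18 | 9-O-tert-butyldimethylsilyl ether of 24 | C=C(C)[C@H]1C[C@@H](O[Si](C)(C)C(C)(C)C)[C@](C)(OC(C)=O)[C@@H](OC(=O)/C(C)=C\C)C[C@@H]2O[C@]2(C)[C@@H](OC(=O)/C(C)=C\C)[C@H]1OC(=O)[C@H](C)CC
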